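In both runs L changes less than J after its first reading: L goes from 62.1% to 57.1% on Saturday's and from 72.0% to 70.5% on Tuesday's, while J goes from 11.6% to 32.2% on Saturday's and from 11.0% to 22.2% on Tuesday's. So I count turnovers on J.

all flasks: L 20 mM

| run | E | D | temperature | remark | time |
|---|---|---|---|---|---|
| Saturday's | 56 mM | 22 mM (fed, over 12 s) | 6 °C | run made earlier |  |
| Tuesday's | 88 mM | 22 mM (fed, over 12 s) | 20 °C | run made earlier |  |
| amber | 40.0 mM | 22.0 mM (fed, over 12 s) |  | at 0 °C until 12 s, from then on at 25 °C | 30 min |
| red | 40.0 mM | 22.0 mM (fed, over 12 s) |  | at 0 °C throughout | 60 min |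

| run | time / min | J / % | L / % |
|---|---|---|---|
| Saturday's | 2.50 | 11.6 | 62.1 |
| Saturday's | 5.00 | 22.3 | 59.8 |
| Saturday's | 8.00 | 27.0 | 57.9 |
| Saturday's | 15.0 | 30.4 | 57.9 |
| Saturday's | 30.0 | 32.2 | 57.1 |
| Tuesday's | 1.00 | 11.0 | 72.0 |
| Tuesday's | 3.00 | 21.0 | 71.9 |
| Tuesday's | 6.00 | 23.4 | 71.7 |
| Tuesday's | 8.00 | 22.5 | 71.3 |
| Tuesday's | 12.0 | 22.2 | 70.5 |

(each reading ± 0.5 percentage points)

- which of the two ends with the higher amount of J, in percent of the L charged ("neither" if they lie within 2 percentage points) (amber / red / neither)
- J at the end, in percent of the L charged, amber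
- J at the end, in percent of the L charged, red

I go down the ladder of clocks. On the fastest rung, L has already dropped to 72.0% at Tuesday's first reading. On the next rung J rises: on Tuesday's it stands at half of its highest reading after 1.00 min. Amber's 30 min therefore holds 30.0 such half-times, and amber runs warmer than Tuesday's after 12 s.

On the slowest rung J falls, and I read this from Tuesday's, with the scatter of two readings in it. I take the usual doubling per 10 K to go from 20 °C to 25 °C:

k(Tuesday's) = ln(23.4% / 22.2%) / (12.0 min − 6.00 min) = 0.00877 /min

k(amber) = k(Tuesday's) · sqrt(2) = 0.0124 /min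

My quantity is the loss count, rate constant times time (a Damköhler number):

N = k(amber) · 30 min = 0.372, so the surviving share is S = exp(−N) = 68.9%

The rise counts 30.0 half-times against a loss count of 0.372, so in amber I expect the rise to be over early and the remaining minutes to be loss. On Saturday's, J still climbs from 30.4% to 32.2%, so I charge red, colder still, with no loss.

The forecast says red, amber 32%, red 38%: “Late in Tuesday's run, J and L fall together, suggesting J + L loss, which is significant when warm.” My own reckoning differs: S on its red figure leaves amber 26.2%, less than its 32%.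

The simulation gives red as the higher, with amber 23.1% and red 35.3%.

    L + D → Q (k = 0.238 /M/s, Ea = 46.0 kJ/mol)
    D + E → Z (k = 0.110 /M/s, Ea = 55.0 kJ/mol)
    Q + Z → J (k = 0.338 /M/s, Ea = 46.0 kJ/mol)
    2 Q → G (k = 0.139 /M/s, Ea = 56.0 kJ/mol)
    J → X (k = 8.57 × 10⁻⁶ /s, Ea = 83.0 kJ/mol)
    (constants at 0 °C)

Amber ends 8.9 percentage points under the forecast. The difference in temperature programme is the main reason that red ends above amber: with that difference taken away, red ends at 16.6% instead of 35.3%. S on red's 35.3% gives 24.3% for amber.

Now take amber read at 12 min. Counting back over the remaining time gives a loss count of 0.223, so J there should be 28.9%; the computed value is 28.1%.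

(The earlier runs and the new flask are simulated for substances that don't exist, and the scatter is random.)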